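## Analysis of the target

Compound 22 is a furofuran lignan, a cis-fused 3,7-dioxabicyclo[3.3.0]octane with an aryl group on each of the two ether carbons next to the ring fusion. Lignan numbering is used throughout: C7, C8 and C9 belong to the half with the free phenol, C7', C8' and C9' to the half with the prenyl ether; ring A is C7–O–C9'–C8'–C8 and ring B is C7'–O–C9–C8–C8'. The four stereocentres are contiguous (7R, 8S, 8'S, 7'R): H8 and H8' are cis, and each aryl group lies on the convex face, trans to the ring carbon on the neighbouring bridgehead, which is the arrangement of the levorotatory pinoresinol series. The bicyclic core is C2-symmetric but the substitution is not, because the two guaiacyl units differ only in what the para oxygen carries, so the two phenols have to be kept apart from the first step. Both C7–O and C7'–O are benzylic ethers para to an oxygen donor and ionise under acid with loss of configuration; the prenyl ether does not survive strong acid, silane/acid reduction, hydrogenation or soft electrophiles; the free phenol is oxidisable. The difficulty is therefore to set four stereocentres as one enantiomer on a skeleton with two labile benzylic centres, and to order the steps so that the prenyl group meets no acid. The plan rests on C7': it is a benzylic carbon with a strong donor aryl, it is bonded to oxygen and to C8', and C8 next to C8' carries the oxygenated carbon C9, so ring B is the ring-expanded isomer of a cyclopropane C8–C8'–C7' with a formyl group (C9) on C8, a donor–acceptor cyclopropane fused to a finished ring A.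

## Retrosynthetic reasoning

The last operations only change what the two phenol oxygens carry. The free phenol of 22 is released from the aryl sulfonate 21 by base, which harms neither benzylic ethers nor the prenyl ether. The O–prenyl bond is cut next: 21 comes from the silyl ether 18 and prenyl bromide 19 by desilylation and O-alkylation in one flask. The prenyl group thus enters after the last acidic step, and the pair sulfonate/silyl ether tells the two phenols apart. A carboxylate ester on the C7 phenol was not used because it would not survive the hydride reduction on the way to 16 and could move between phenoxides at the desilylation.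

In 18 the cut is at C8–H and one C9–H: 18 is the dihydro form of the enol ether 17, in which C8=C9 is the alkene of ring B. The forward step must add a proton at C8 and a hydride at C9 and leave the two benzylic ethers alone. The bicyclic frame dictates a cis ring fusion, so C8 needs no external control.

Ring B of 17 is opened at C7'–O and C7' is reconnected to C8, which leads to the formyl cyclopropane 16. This is the best place to cut, because C7' carries the one substituent that can stabilise a cation, and C8 with its formyl group is the one place that can hold the matching negative charge as an enolate. The gain is that ring A, with C7 and C8' in place, can be made first, and that the configuration at C7' need not be controlled before this point. The forward reaction must ionise the C8–C7' bond only. The C7' aryl is therefore a silyl ether (donor) and the C7 aryl a sulfonate (acceptor), so that the C7–O benzylic ether stays closed.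

The aldehyde 16 is traced to the primary alcohol 15 and this to the methyl ester 14. The ester is needed one step earlier: a sulfur ylide would turn an aldehyde into an epoxide, whereas an enoate accepts it in conjugate fashion.

In 14 the two cyclopropane bonds to C7' (C7'–C8' and C7'–C8) are cut. This gives the dihydrofuran ester 8 and a benzylidene unit, supplied as the sulfonium ylide 13 made in the flask from the salt 12. The forward step must add the ylide to C8' on the face away from the C7 aryl; this fixes C8' (and C8) relative to C7. Which way the aryl on C7' points does not matter.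

The salt 12 is cut at C–S to the benzylic bromide 11, which comes from the alcohol 10, the aldehyde 9 and vanillin 1 by functional-group changes only.

The ring alkene of 8 (C8=C8') is cut by ring-closing metathesis to the diene 7, and the O–C9' bond of 7 to the alcohol 5 and allyl bromide 6. The ring is closed on an intact C7 stereocentre, so nothing has to be controlled in these steps.

The C7–C8 bond of 5 is the bond of a Morita–Baylis–Hillman reaction between the aldehyde 2 and an acrylate. This is the only step that needs an external source of chirality. Because simple alkyl acrylates give poor induction, the activated acrylate 3 is used and the adduct 4 is then converted into the methyl ester 5. The aldehyde 2 is the sulfonate of vanillin 1, so both halves of 22 start from 1.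

## Alternatives that were turned down

Alternative 1: The cuts are C7'–C8' and C7–C8 on a preformed butyrolactone whose carbonyl carbon is C9. In the forward key step the deprotonated dithiane A2 (C7' as an acyl anion equivalent) adds to C8' of the sugar-derived butenolide A1 anti to its silyloxymethyl group, and the lactone enolate is trapped at C8 by an O-silylated vanillin (the aldehyde A9 of alternative 3), giving A3.
- For it: the three-component coupling is a well-tried way into lignans; the absolute configuration comes from the chiral pool with a dependable anti addition; the two aryl groups enter as separate reagents, so they never need to be told apart. On precedent and on the source of chirality it is stronger than the chosen route.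
- Against it: A3 is far from 22. C7' is still at the ketone oxidation level, and C9' carries the extra carbon of the control element, which must be excised by lactone reduction and glycol cleavage. The C7 carbinol is formed with little control, and both ether rings remain to be closed through benzylic cations. Unmasking the dithiane with thiophilic metal salts or oxidants endangers the prenyl alkene of A2, and the acid ring closures endanger the prenyl ether.
- Comparison: the chosen route ends three steps after its key step, forms ring B and C7' in that step, and keeps the prenyl group out of all acidic chemistry. The price is a less secure key step.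

Alternative 2: The cuts are the two aryl–carbon bonds at C7 and C7'. In the forward key step a strong Lewis acid ionises the C2-symmetric bis-lactol diacetate A4 to bicyclic oxocarbenium ions, and two molecules of the arylzinc bromide A5 add from the convex face to give the bis-silyl ether A6.
- For it: it is the shortest and most convergent plan, it uses the hidden symmetry of the core, and convex-face addition to a cis-fused bicyclic cation is well founded. On step count it is clearly stronger than the chosen route.
- Against it: both aryl groups are the same. Desilylation of A6 gives the diphenol A7, and 22 then requires alkylation of exactly one of two homotopic phenols, which can only be statistical (one mono-ether, but accompanied by bis-ether and unchanged A7). The first electron-rich benzylic ether must also survive the Lewis acid while the second acetate ionises, and enantiopure A4 needs a synthesis of its own.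
- Comparison: the chosen route is longer, but the two phenols are different from the first step and the absolute configuration comes from a catalytic step on vanillin.

Alternative 3: The cuts are C7–C8 and the lactone bond O–C9'. In the forward key step a divalent samarium reagent reduces the aldehyde A9 to its ketyl, which adds to C8 of the dihydrofuran ester A8 anti to the C7' aryl; after protonation at C8' the C7 alkoxide closes onto the ester and gives the lactone A10.
- For it: A8 is the prenyl analogue of 8, so the early chemistry is shared; the prenyl ether is present from the start; C7–C8 and a ring form in one step; the lactone enforces the cis fusion. It needs no late phenol manipulation, which is a point in its favour.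
- Against it: the ketyl of an aromatic aldehyde is stabilised and prefers pinacol coupling to addition to a trisubstituted enoate. Nothing strong controls the new C7 centre. The C9' carbonyl must then be reduced to CH2, and the usual lactol/silane/Lewis acid sequence is not compatible with the prenyl ether or the benzylic ethers.
- Comparison: the chosen route sets C7 under catalyst control before any ring exists, forms the second benzylic centre by a stereoconvergent ionic closure, and introduces the prenyl group after the acid steps.

Key step: step 13

## Route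

Assumption: α-isocupreine, the quinine-derived pseudoenantiomer of β-isocupreidine, is taken to be at hand (made from quinine, not counted as a step) and to give the (S)-adduct, since β-isocupreidine gives the (R)-adduct.

Abbreviations: TBS = tert-butyldimethylsilyl; tosyl = p-toluenesulfonyl.

Step 1
Reactants: 1 vanillin (4-hydroxy-3-methoxybenzaldehyde)
Product: 2 4-formyl-2-methoxyphenyl 4-methylbenzenesulfonate
Conditions: TsCl, K2CO3, acetone, rt
Reagents that add atoms: p-toluenesulfonyl chloride, Cc1ccc(S(=O)(=O)Cl)cc1
Why: Sulfonylation of the phenol; the aryl sulfonate withstands amines, ylides, aluminium hydride, Lewis acids and fluoride at room temperature, makes the aldehyde more electrophilic for step 2 and later holds the C7 benzylic ether closed.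

Step 2
Reactants: 2 4-formyl-2-methoxyphenyl 4-methylbenzenesulfonate; 3 1,1,1,3,3,3-hexafluoropropan-2-yl acrylate
Product: 4 1,1,1,3,3,3-hexafluoropropan-2-yl (S)-2-{hydroxy[3-methoxy-4-(tosyloxy)phenyl]methyl}acrylate
Conditions: α-isocupreine (10 mol%), DMF, −55 °C
Reagents that add atoms: none
Why: Enantioselective Morita–Baylis–Hillman reaction: the quinuclidine nitrogen adds to the activated acrylate and the phenolic OH of the catalyst organises the aldol step by hydrogen bonding, which sets C7 as (S). The fluorinated ester provides the rate and the induction that methyl acrylate lacks.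

Step 3
Reactants: 4 1,1,1,3,3,3-hexafluoropropan-2-yl (S)-2-{hydroxy[3-methoxy-4-(tosyloxy)phenyl]methyl}acrylate
Product: 5 methyl (S)-2-{hydroxy[3-methoxy-4-(tosyloxy)phenyl]methyl}acrylate
Conditions: MeOH, Et3N (cat.), rt
Reagents that add atoms: methanol, CO
Why: Transesterification of an activated ester under mild amine catalysis; the carbinol centre is not involved and the aryl sulfonate is inert. The methyl ester is wanted because an enolate of the fluorinated ester could expel its alkoxide in step 10.

Step 4
Reactants: 5 methyl (S)-2-{hydroxy[3-methoxy-4-(tosyloxy)phenyl]methyl}acrylate; 6 allyl bromide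
Product: 7 methyl (S)-2-{(allyloxy)[3-methoxy-4-(tosyloxy)phenyl]methyl}acrylate
Conditions: Ag2O, 4 Å MS, CH2Cl2, rt, dark
Reagents that add atoms: none
Why: Silver-oxide-assisted Williamson etherification; no free alkoxide is formed, so retro-aldol cleavage, oxa-Michael addition to the acrylate and racemisation are avoided, and the C7–O bond is retained.

Step 5
Reactants: 7 methyl (S)-2-{(allyloxy)[3-methoxy-4-(tosyloxy)phenyl]methyl}acrylate
Product: 8 methyl (S)-2-[3-methoxy-4-(tosyloxy)phenyl]-2,5-dihydrofuran-3-carboxylate
Conditions: second-generation Grubbs catalyst RuCl2(=CHPh)(H2IMes)(PCy3) (3 mol%), CH2Cl2, 40 °C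
Reagents that add atoms: none
Why: Ring-closing metathesis between the allyl ether and the 1,1-disubstituted acrylate closes the five-membered ring with loss of ethene; the carbene-ligated catalyst handles electron-poor disubstituted alkenes, and the stereocentre is not part of the reacting alkenes.

Step 6
Reactants: 1 vanillin
Product: 9 4-(tert-butyldimethylsilyloxy)-3-methoxybenzaldehyde
Conditions: TBSCl, imidazole, DMF, rt
Reagents that add atoms: tert-butyldimethylsilyl chloride, CC(C)(C)[Si](C)(C)Cl
Why: Standard silylation of a phenol; the silyl ether keeps the para oxygen a strong donor for step 13 and can be removed by fluoride next to the aryl sulfonate.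

Step 7
Reactants: 9 4-(tert-butyldimethylsilyloxy)-3-methoxybenzaldehyde
Product: 10 [4-(tert-butyldimethylsilyloxy)-3-methoxyphenyl]methanol
Conditions: NaBH4, MeOH, 0 °C
Reagents that add atoms: none
Why: Borohydride reduction of an aromatic aldehyde; a short reaction at 0 °C leaves the aryl silyl ether intact.

Step 8
Reactants: 10 [4-(tert-butyldimethylsilyloxy)-3-methoxyphenyl]methanol
Product: 11 [4-(bromomethyl)-2-methoxyphenoxy](tert-butyl)dimethylsilane
Conditions: PBr3, Et2O, 0 °C
Reagents that add atoms: phosphorus tribromide, BrP(Br)Br
Why: Conversion of an electron-rich benzylic alcohol into the bromide through its phosphite ester; the reactive bromide is carried on without chromatography.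

Step 9
Reactants: 11 [4-(bromomethyl)-2-methoxyphenoxy](tert-butyl)dimethylsilane
Product: 12 1-[4-(tert-butyldimethylsilyloxy)-3-methoxybenzyl]tetrahydrothiophen-1-ium bromide
Conditions: tetrahydrothiophene, acetone, rt
Reagents that add atoms: tetrahydrothiophene, C1CCSC1
Why: S-Alkylation of a sulfide by a reactive benzylic bromide; the sulfonium salt should precipitate and be collected by filtration.

Step 10
Reactants: 12 1-[4-(tert-butyldimethylsilyloxy)-3-methoxybenzyl]tetrahydrothiophen-1-ium bromide; 8 methyl (S)-2-[3-methoxy-4-(tosyloxy)phenyl]-2,5-dihydrofuran-3-carboxylate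
Product: 14 methyl (1S,2S,5S,6R)-6-[4-(tert-butyldimethylsilyloxy)-3-methoxyphenyl]-2-[3-methoxy-4-(tosyloxy)phenyl]-3-oxabicyclo[3.1.0]hexane-1-carboxylate, via sulfonium ylide 13 (not isolated)
Conditions: LiN(SiMe3)2, THF, −78 °C; then 8, −78 °C to rt
Reagents that add atoms: none
Why: Corey–Chaykovsky-type cyclopropanation by a semi-stabilised sulfonium benzylide (Michael-initiated ring closure): the ylide carbon adds to C8' on the ring face opposite the C7 aryl and the ester enolate then displaces the sulfide at C7' in a 3-exo-tet closure, so C8' and C8 are set relative to C7. The C7' aryl is expected mainly exo, away from ring A, and its configuration is erased in step 13.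

Step 11
Reactants: 14 methyl (1S,2S,5S,6R)-6-[4-(tert-butyldimethylsilyloxy)-3-methoxyphenyl]-2-[3-methoxy-4-(tosyloxy)phenyl]-3-oxabicyclo[3.1.0]hexane-1-carboxylate
Product: 15 {(1R,2S,5S,6R)-6-[4-(tert-butyldimethylsilyloxy)-3-methoxyphenyl]-2-[3-methoxy-4-(tosyloxy)phenyl]-3-oxabicyclo[3.1.0]hexan-1-yl}methanol
Conditions: i-Bu2AlH, CH2Cl2, −78 to 0 °C; aq. potassium sodium tartrate
Reagents that add atoms: none
Why: Hydride reduction of the ester to the primary alcohol; aryl sulfonate, aryl silyl ether and cyclopropane are inert to the aluminium hydride at low temperature, and the neutral tartrate work-up keeps acid away from the cyclopropylcarbinol. The change of the C1 descriptor reflects changed priorities only.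

Step 12
Reactants: 15 {(1R,2S,5S,6R)-6-[4-(tert-butyldimethylsilyloxy)-3-methoxyphenyl]-2-[3-methoxy-4-(tosyloxy)phenyl]-3-oxabicyclo[3.1.0]hexan-1-yl}methanol
Product: 16 (1S,2S,5S,6R)-6-[4-(tert-butyldimethylsilyloxy)-3-methoxyphenyl]-2-[3-methoxy-4-(tosyloxy)phenyl]-3-oxabicyclo[3.1.0]hexane-1-carbaldehyde
Conditions: (n-Pr)4N[RuO4] (5 mol%), NMO, 4 Å MS, CH2Cl2, rt
Reagents that add atoms: none
Why: Ley–Griffith oxidation of a primary alcohol to the aldehyde under neutral conditions, which matters because the product is a donor–acceptor cyclopropane; C8 is quaternary, so no α-centre can epimerise.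

Step 13
Reactants: 16 (1S,2S,5S,6R)-6-[4-(tert-butyldimethylsilyloxy)-3-methoxyphenyl]-2-[3-methoxy-4-(tosyloxy)phenyl]-3-oxabicyclo[3.1.0]hexane-1-carbaldehyde
Product: 17 (1S,3aS,4R)-4-[4-(tert-butyldimethylsilyloxy)-3-methoxyphenyl]-1-[3-methoxy-4-(tosyloxy)phenyl]-3a,4-dihydro-1H,3H-furo[3,4-c]furan (bicyclic enol ether with the alkene C8=C9)
Conditions: Sc(OTf)3 (10 mol%), 4 Å MS, CH2Cl2, −20 to 0 °C; Et3N quench
Reagents that add atoms: none
Why: Sc(OTf)3 binds the formyl oxygen, and the C8–C7' bond, the only cyclopropane bond flanked by the acceptor carbon C8 and the donor carbon C7' with its para-silyloxyaryl group, ionises to a scandium enolate C8=C9–O and a para-silyloxybenzylic cation at C7'. The enolate oxygen then bonds to C7' and the Lewis acid is released, a net 1,3-shift of C7' from carbon to oxygen driven by loss of cyclopropane strain; this is the Cloke–Wilson rearrangement of a donor–acceptor cyclopropyl aldehyde to a 2,3-dihydrofuran, here on a bicyclic substrate. Ring B (C7'–O–C9=C8–C8') closes by 5-exo-trig attack of the in-plane oxygen lone pair of the enolate on the cation, an (enolendo)-exo closure that is open to oxygen, whereas attack through carbon could only return the cyclopropane. The one stereocentre formed is C7', and it is controlled by the resident centre C8': the planar cation has lost the configuration it had in 16, and in the closing transition state the aryl group takes the side away from C9', which gives the trans-4,5-disubstituted dihydrofuran with the aryl on the convex face (7'R), so both C7' epimers of 16 should converge. The step needs ionisation at C7' only: the C7–O benzylic ether of ring A is held closed by its electron-poor sulfonyloxyaryl group and by poor alignment with the cyclopropane bond, and C7 and C8' are not touched. Low temperature, a catalytic amount of Lewis acid, molecular sieves and the amine quench are meant to keep the acid-labile enol ether, whose C7–O bond has become allylic, from ionising again.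

Step 14
Reactants: 17 (1S,3aS,4R)-4-[4-(tert-butyldimethylsilyloxy)-3-methoxyphenyl]-1-[3-methoxy-4-(tosyloxy)phenyl]-3a,4-dihydro-1H,3H-furo[3,4-c]furan
Product: 18 (1R,3aS,4R,6aS)-4-[4-(tert-butyldimethylsilyloxy)-3-methoxyphenyl]-1-[3-methoxy-4-(tosyloxy)phenyl]tetrahydro-1H,3H-furo[3,4-c]furan
Conditions: Et3SiH, CF3CO2H, CH2Cl2, −78 to −40 °C; Et3N then aq. NaHCO3
Reagents that add atoms: none
Why: Ionic hydrogenation of a cyclic enol ether: protonation at C8 gives the oxocarbenium ion at C9, which the silane reduces. C8 is set in the protonation, which can only lead to the cis-fused bicycle because a trans-fused five/five oxocarbenium ion is far too strained, so H8 ends cis to H8' (8S); catalytic hydrogenation was not chosen because both aryl groups flank the convex face that the catalyst would have to reach. Low temperature and excess silane are meant to let hydride capture outrun ionisation of the C7'–O bond.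

Step 15
Reactants: 18 (1R,3aS,4R,6aS)-4-[4-(tert-butyldimethylsilyloxy)-3-methoxyphenyl]-1-[3-methoxy-4-(tosyloxy)phenyl]tetrahydro-1H,3H-furo[3,4-c]furan; 19 prenyl bromide (1-bromo-3-methylbut-2-ene)
Product: 21 2-methoxy-4-[(1R,3aS,4R,6aS)-4-{3-methoxy-4-[(3-methylbut-2-en-1-yl)oxy]phenyl}tetrahydro-1H,3H-furo[3,4-c]furan-1-yl]phenyl 4-methylbenzenesulfonate, via caesium phenoxide 20 (not isolated)
Conditions: CsF, DMF, rt
Reagents that add atoms: none
Why: Fluoride cleaves the aryl silyl ether and the caesium phenoxide is alkylated in the same flask by the primary allylic bromide (Williamson ether synthesis, SN2 at the unsubstituted terminus). The aryl sulfonate on the other phenol is not attacked by fluoride or phenoxide at room temperature, so only the C7' aryl is prenylated.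

Step 16
Reactants: 21 2-methoxy-4-[(1R,3aS,4R,6aS)-4-{3-methoxy-4-[(3-methylbut-2-en-1-yl)oxy]phenyl}tetrahydro-1H,3H-furo[3,4-c]furan-1-yl]phenyl 4-methylbenzenesulfonate
Product: 22 2-methoxy-4-[(1R,3aS,4R,6aS)-4-{3-methoxy-4-[(3-methylbut-2-en-1-yl)oxy]phenyl}tetrahydro-1H,3H-furo[3,4-c]furan-1-yl]phenol (CNP0185952.2)
Conditions: KOH, MeOH–THF–H2O, 60 °C; then aq. NH4Cl
Reagents that add atoms: none
Why: Hydroxide attacks the sulfur of the aryl sulfonate and releases the phenoxide (S–O cleavage); the benzylic ethers, the prenyl ether and all four stereocentres are stable to base at this temperature, and the only acid is the buffered quench.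

## Compound list

1 | vanillin (4-hydroxy-3-methoxybenzaldehyde) | COc1cc(C=O)ccc1O | starting material
2 | 4-formyl-2-methoxyphenyl 4-methylbenzenesulfonate | COc1cc(C=O)ccc1OS(=O)(=O)c1ccc(C)cc1 | intermediate
3 | 1,1,1,3,3,3-hexafluoropropan-2-yl acrylate | C=CC(=O)OC(C(F)(F)F)C(F)(F)F | starting material
4 | 1,1,1,3,3,3-hexafluoropropan-2-yl (S)-2-{hydroxy[3-methoxy-4-(tosyloxy)phenyl]methyl}acrylate | C=C(C(=O)OC(C(F)(F)F)C(F)(F)F)[C@@H](O)c1ccc(OS(=O)(=O)c2ccc(C)cc2)c(OC)c1 | intermediate
5 | methyl (S)-2-{hydroxy[3-methoxy-4-(tosyloxy)phenyl]methyl}acrylate | C=C(C(=O)OC)[C@@H](O)c1ccc(OS(=O)(=O)c2ccc(C)cc2)c(OC)c1 | intermediate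
6 | allyl bromide | C=CCBr | starting material
7 | methyl (S)-2-{(allyloxy)[3-methoxy-4-(tosyloxy)phenyl]methyl}acrylate | C=CCO[C@H](C(=C)C(=O)OC)c1ccc(OS(=O)(=O)c2ccc(C)cc2)c(OC)c1 | intermediate
8 | methyl (S)-2-[3-methoxy-4-(tosyloxy)phenyl]-2,5-dihydrofuran-3-carboxylate | COC(=O)C1=CCO[C@H]1c1ccc(OS(=O)(=O)c2ccc(C)cc2)c(OC)c1 | intermediate
9 | 4-(tert-butyldimethylsilyloxy)-3-methoxybenzaldehyde | COc1cc(C=O)ccc1O[Si](C)(C)C(C)(C)C | intermediate
10 | [4-(tert-butyldimethylsilyloxy)-3-methoxyphenyl]methanol | COc1cc(CO)ccc1O[Si](C)(C)C(C)(C)C | intermediate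
11 | [4-(bromomethyl)-2-methoxyphenoxy](tert-butyl)dimethylsilane | COc1cc(CBr)ccc1O[Si](C)(C)C(C)(C)C | intermediate
12 | 1-[4-(tert-butyldimethylsilyloxy)-3-methoxybenzyl]tetrahydrothiophen-1-ium bromide | COc1cc(C[S+]2CCCC2)ccc1O[Si](C)(C)C(C)(C)C.[Br-] | intermediate
13 | tetrahydrothiophenium [4-(tert-butyldimethylsilyloxy)-3-methoxyphenyl]methylide (sulfonium ylide, not isolated) | COc1cc([CH-][S+]2CCCC2)ccc1O[Si](C)(C)C(C)(C)C | intermediate
14 | methyl (1S,2S,5S,6R)-6-[4-(tert-butyldimethylsilyloxy)-3-methoxyphenyl]-2-[3-methoxy-4-(tosyloxy)phenyl]-3-oxabicyclo[3.1.0]hexane-1-carboxylate | COC(=O)[C@]12[C@H](c3ccc(OS(=O)(=O)c4ccc(C)cc4)c(OC)c3)OC[C@H]1[C@@H]2c1ccc(O[Si](C)(C)C(C)(C)C)c(OC)c1 | intermediate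
15 | {(1R,2S,5S,6R)-6-[4-(tert-butyldimethylsilyloxy)-3-methoxyphenyl]-2-[3-methoxy-4-(tosyloxy)phenyl]-3-oxabicyclo[3.1.0]hexan-1-yl}methanol | OC[C@]12[C@H](c3ccc(OS(=O)(=O)c4ccc(C)cc4)c(OC)c3)OC[C@H]1[C@@H]2c1ccc(O[Si](C)(C)C(C)(C)C)c(OC)c1 | intermediate
16 | (1S,2S,5S,6R)-6-[4-(tert-butyldimethylsilyloxy)-3-methoxyphenyl]-2-[3-methoxy-4-(tosyloxy)phenyl]-3-oxabicyclo[3.1.0]hexane-1-carbaldehyde | O=C[C@]12[C@H](c3ccc(OS(=O)(=O)c4ccc(C)cc4)c(OC)c3)OC[C@H]1[C@@H]2c1ccc(O[Si](C)(C)C(C)(C)C)c(OC)c1 | intermediate
17 | (1S,3aS,4R)-4-[4-(tert-butyldimethylsilyloxy)-3-methoxyphenyl]-1-[3-methoxy-4-(tosyloxy)phenyl]-3a,4-dihydro-1H,3H-furo[3,4-c]furan | COc1cc([C@@H]2OC=C3[C@H]2CO[C@H]3c2ccc(OS(=O)(=O)c4ccc(C)cc4)c(OC)c2)ccc1O[Si](C)(C)C(C)(C)C | intermediate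
18 | (1R,3aS,4R,6aS)-4-[4-(tert-butyldimethylsilyloxy)-3-methoxyphenyl]-1-[3-methoxy-4-(tosyloxy)phenyl]tetrahydro-1H,3H-furo[3,4-c]furan | COc1cc([C@@H]2OC[C@@H]3[C@H]2CO[C@H]3c2ccc(O[Si](C)(C)C(C)(C)C)c(OC)c2)ccc1OS(=O)(=O)c1ccc(C)cc1 | intermediate
19 | prenyl bromide (1-bromo-3-methylbut-2-ene) | CC(C)=CCBr | starting material
20 | caesium 2-methoxy-4-{(1R,3aS,4R,6aS)-4-[3-methoxy-4-(tosyloxy)phenyl]tetrahydro-1H,3H-furo[3,4-c]furan-1-yl}phenoxide (not isolated) | COc1cc([C@@H]2OC[C@@H]3[C@H]2CO[C@H]3c2ccc([O-])c(OC)c2)ccc1OS(=O)(=O)c1ccc(C)cc1.[Cs+] | intermediate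
21 | 2-methoxy-4-[(1R,3aS,4R,6aS)-4-{3-methoxy-4-[(3-methylbut-2-en-1-yl)oxy]phenyl}tetrahydro-1H,3H-furo[3,4-c]furan-1-yl]phenyl 4-methylbenzenesulfonate | COc1cc([C@@H]2OC[C@@H]3[C@H]2CO[C@H]3c2ccc(OCC=C(C)C)c(OC)c2)ccc1OS(=O)(=O)c1ccc(C)cc1 | intermediate
22 | 2-methoxy-4-[(1R,3aS,4R,6aS)-4-{3-methoxy-4-[(3-methylbut-2-en-1-yl)oxy]phenyl}tetrahydro-1H,3H-furo[3,4-c]furan-1-yl]phenol | COc1cc([C@@H]2OC[C@@H]3[C@H]2CO[C@H]3c2ccc(OCC=C(C)C)c(OC)c2)ccc1O | target

## Step count and weak points

Total: 16 steps. Longest linear sequence: 12 steps (steps 1 to 5 and 10 to 16); steps 6 to 9 are the side branch to the sulfonium salt 12.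

Step 13 (key step). Three things may go wrong:
- The closure may not be fully stereoconvergent, so part of the material closes with the C7' aryl on the concave face.
- The ion pair may lose a proton instead of closing, which gives ring-opened isomers.
- The Lewis acid may ionise the allylic, benzylic C7–O bond of the product, with epimerisation at C7 or oligomerisation of the enol ether.

The fallback sets out from 16 and comes back at 18. The aldehyde is oxidised with buffered NaClO2 (2-methyl-2-butene as scavenger) to the carboxylic acid F1. A catalytic Brønsted acid (TfOH, CH2Cl2, low temperature) then opens the same C8–C7' bond with the carboxyl group as the internal nucleophile and protonation at C8, giving the cis-fused lactone F2, a robust compound in which the aryl can settle on the convex face. LiBH4 reduces the lactone to the diol F3, and a trace of camphorsulfonic acid closes ring B through the C7' benzylic cation to 18. This costs two more steps, avoids the enol ether altogether and also replaces step 14.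

Step 14. The protonated enol ether may fragment at C7'–O into an aldehyde and the benzylic cation before hydride arrives, and the silane would then reduce C7' and leave ring B open; epimerisation at C7' by the same ionisation is the milder form of this failure. The fallback sets out from 17 and comes back at 18. Hydration with pyridinium p-toluenesulfonate in wet THF gives the lactol F4 (protonation at C8 again on the convex face). NaBH4 reduces its open hydroxy aldehyde form to the diol F3, and the acid-catalysed cyclodehydration described above gives 18. No hydride donor is then present together with acid.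

Step 10. The ylide may add too slowly to the trisubstituted cyclic enoate and decompose. The base or the ylide may remove a proton from C9' of 8 and shift the double bond into conjugation with the ring oxygen. Attack at C8' may not be fully selective for the face away from the C7 aryl. The fallback sets out from 9 and 8 and comes back at 14. Condensation of 9 with p-toluenesulfonohydrazide gives the tosylhydrazone F5. Its sodium salt, warmed in the presence of 8, releases the aryldiazomethane F6, which adds as a 1,3-dipole to the enoate (carbon to C8', nitrogen to C8, on the face away from the C7 aryl) to give the 1-pyrazoline F7. Irradiation expels dinitrogen and closes the cyclopropane to 14 under neutral conditions.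

Step 2. The induction or the conversion with this aldehyde may be insufficient, and a second molecule of aldehyde may be taken up into a dioxanone. The fallback sets out from 2 and comes back at 5. The DABCO-mediated Morita–Baylis–Hillman reaction of 2 with methyl acrylate gives the racemic methyl ester F8, and the enantiomers are separated by preparative chromatography on a chiral stationary phase. The (S)-enantiomer is 5, so step 3 is replaced as well.

## Further compounds

F1 | step 13 | (1S,2S,5S,6R)-6-[4-(tert-butyldimethylsilyloxy)-3-methoxyphenyl]-2-[3-methoxy-4-(tosyloxy)phenyl]-3-oxabicyclo[3.1.0]hexane-1-carboxylic acid | OC(=O)[C@]12[C@H](c3ccc(OS(=O)(=O)c4ccc(C)cc4)c(OC)c3)OC[C@H]1[C@@H]2c1ccc(O[Si](C)(C)C(C)(C)C)c(OC)c1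
F2 | step 13 | (3R,3aS,6R,6aR)-3-[4-(tert-butyldimethylsilyloxy)-3-methoxyphenyl]-6-[3-methoxy-4-(tosyloxy)phenyl]tetrahydro-1H,3H-furo[3,4-c]furan-1-one | COc1cc([C@@H]2OC[C@@H]3[C@H]2C(=O)O[C@H]3c2ccc(O[Si](C)(C)C(C)(C)C)c(OC)c2)ccc1OS(=O)(=O)c1ccc(C)cc1
F3 | step 13 | (R)-[4-(tert-butyldimethylsilyloxy)-3-methoxyphenyl]{(3S,4S,5R)-4-(hydroxymethyl)-5-[3-methoxy-4-(tosyloxy)phenyl]tetrahydrofuran-3-yl}methanol | COc1cc([C@@H]2OC[C@@H]([C@@H](O)c3ccc(O[Si](C)(C)C(C)(C)C)c(OC)c3)[C@H]2CO)ccc1OS(=O)(=O)c1ccc(C)cc1
F4 | step 14 | (3R,3aS,6R,6aR)-3-[4-(tert-butyldimethylsilyloxy)-3-methoxyphenyl]-6-[3-methoxy-4-(tosyloxy)phenyl]tetrahydro-1H,3H-furo[3,4-c]furan-1-ol (both configurations at C1) | COc1cc([C@@H]2OC[C@@H]3[C@H]2C(O)O[C@H]3c2ccc(O[Si](C)(C)C(C)(C)C)c(OC)c2)ccc1OS(=O)(=O)c1ccc(C)cc1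
F5 | step 10 | (E)-N'-[4-(tert-butyldimethylsilyloxy)-3-methoxybenzylidene]-4-methylbenzenesulfonohydrazide | COc1cc(/C=N/NS(=O)(=O)c2ccc(C)cc2)ccc1O[Si](C)(C)C(C)(C)C
F6 | step 10 | tert-butyl[4-(diazomethyl)-2-methoxyphenoxy]dimethylsilane | COc1cc(C=[N+]=[N-])ccc1O[Si](C)(C)C(C)(C)C
F7 | step 10 | methyl 3-[4-(tert-butyldimethylsilyloxy)-3-methoxyphenyl]-6-[3-methoxy-4-(tosyloxy)phenyl]-3,3a,4,6-tetrahydro-6aH-furo[3,4-c]pyrazole-6a-carboxylate (ring fusion and aryl-bearing ring carbon as in 14, pyrazoline carbon C3 as a mixture) | COC(=O)[C@]12[C@H](c3ccc(OS(=O)(=O)c4ccc(C)cc4)c(OC)c3)OC[C@H]1C(c1ccc(O[Si](C)(C)C(C)(C)C)c(OC)c1)N=N2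
F8 | step 2 | racemic methyl 2-{hydroxy[3-methoxy-4-(tosyloxy)phenyl]methyl}acrylate | C=C(C(=O)OC)C(O)c1ccc(OS(=O)(=O)c2ccc(C)cc2)c(OC)c1
A1 | alternative 1 | (S)-5-[(tert-butyldimethylsilyloxy)methyl]furan-2(5H)-one | O=C1C=C[C@@H](CO[Si](C)(C)C(C)(C)C)O1
A2 | alternative 1 | 2-{3-methoxy-4-[(3-methylbut-2-en-1-yl)oxy]phenyl}-1,3-dithiane | COc1cc(C2SCCCS2)ccc1OCC=C(C)C
A3 | alternative 1 | trans-α,β-disubstituted γ-butyrolactone (dithiane and aldol adduct) | O=C1O[C@H](CO[Si](C)(C)C(C)(C)C)[C@@H](C2(c3ccc(OCC=C(C)C)c(OC)c3)SCCCS2)[C@@H]1[C@@H](O)c1ccc(O[Si](C(C)C)(C(C)C)C(C)C)c(OC)c1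
A4 | alternative 2 | (3aS,6aS)-tetrahydro-1H,3H-furo[3,4-c]furan-1,4-diyl diacetate (anomeric mixture) | CC(=O)OC1OC[C@@H]2[C@H]1COC2OC(C)=O
A5 | alternative 2 | bromo[3-methoxy-4-(triisopropylsilyloxy)phenyl]zinc | COc1cc([Zn]Br)ccc1O[Si](C(C)C)(C(C)C)C(C)C
A6 | alternative 2 | (1R,3aS,4R,6aS)-1,4-bis[3-methoxy-4-(triisopropylsilyloxy)phenyl]tetrahydro-1H,3H-furo[3,4-c]furan | COc1cc([C@@H]2OC[C@@H]3[C@H]2CO[C@H]3c2ccc(O[Si](C(C)C)(C(C)C)C(C)C)c(OC)c2)ccc1O[Si](C(C)C)(C(C)C)C(C)C
A7 | alternative 2 | 4,4'-[(1R,3aS,4R,6aS)-tetrahydro-1H,3H-furo[3,4-c]furan-1,4-diyl]bis(2-methoxyphenol) (levorotatory pinoresinol) | COc1cc([C@@H]2OC[C@@H]3[C@H]2CO[C@H]3c2ccc(O)c(OC)c2)ccc1O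
A8 | alternative 3 | methyl (S)-2-{3-methoxy-4-[(3-methylbut-2-en-1-yl)oxy]phenyl}-2,5-dihydrofuran-3-carboxylate | COC(=O)C1=CCO[C@H]1c1ccc(OCC=C(C)C)c(OC)c1
A9 | alternative 3 | 3-methoxy-4-(triisopropylsilyloxy)benzaldehyde | COc1cc(C=O)ccc1O[Si](C(C)C)(C(C)C)C(C)C
A10 | alternative 3 | cis-fused furofuranone with the lactone carbonyl at C9' | COc1cc([C@@H]2OC(=O)[C@@H]3[C@H]2CO[C@H]3c2ccc(OCC=C(C)C)c(OC)c2)ccc1O[Si](C(C)C)(C(C)C)C(C)C
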